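Numbering follows the germacrane skeleton: ring carbons C1–C10, lactone carbonyl C12 on O6, methylene C13, methyl C14, hydroxymethyl C15.
Retrosynthesis: after the O15 silyl ether, the furanone is cut at C2–C3 and at its enol-ether O–C3 bond. This is possible because C2–C3 lies 1,5 to the C10 oxygen (O–C10–C1–C2, then C3), so the ring oxygen can first hold C3 as an ester in a nine-membered lactone and carry it across the C1–C10 ring.
Further cuts: C4=C5 (metathesis), O8–acyl, C7–C8 (allylation), O10–C3 (acylation), C1–C2 and C9–C10.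
Forward: the butenolide (C5–C7, C11–C13) and the ketone ester (C1–C4, C8–C10, C14, C15) are joined at C7–C8, which creates the α-methylene γ-lactone; the nine-membered lactone closes at C4=C5; the key step then closes the ten-membered carbocycle and the furanone together.
Stereochemistry: C10 from (S)-lactic acid by alkylation of its dioxolanone enolate, C6 from (R)-2-vinyloxirane, C7 and C8 from the chromium allylation under control of C6, with C8 inverted when the isobutyrate is introduced; 4Z is enforced by the ring.

Key step: step 16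

Assumption: (R)-2-vinyloxirane (15) and (phenylselanyl)acetic acid (16) are taken as catalogue compounds; the C3 epimers of 18–20 are carried as a mixture because that carbon (later C11) becomes sp2.

Step 1
Reactants: 1 methyl 2-(hydroxymethyl)prop-2-enoate
Product: 2 methyl 2-({[tert-butyl(dimethyl)silyl]oxy}methyl)prop-2-enoate
Conditions: TBSCl, imidazole, CH2Cl2, 0 °C to rt
Reagents that add atoms: tert-butyldimethylsilyl chloride, CC(C)(C)[Si](C)(C)Cl
Why: Imidazole-mediated silyl ether formation on the primary allylic alcohol masks O15 for all later base and metal steps.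

Step 2
Reactants: 2 methyl 2-({[tert-butyl(dimethyl)silyl]oxy}methyl)prop-2-enoate
Product: 3 2-({[tert-butyl(dimethyl)silyl]oxy}methyl)prop-2-enoic acid
Conditions: LiOH, THF/H2O, 0 °C; then 1 M HCl to pH 4
Reagents that add atoms: lithium hydroxide, [Li+].[OH-]
Why: Saponification of the methyl ester at low temperature should leave the primary silyl ether intact and gives the acid (C3, C4, C15) for the later ester at O10.

Step 3
Reactants: 4 (S)-lactic acid; 5 pivalaldehyde (2,2-dimethylpropanal)
Product: 6 (2S,5S)-2-tert-butyl-5-methyl-1,3-dioxolan-4-one (cis)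
Conditions: TsOH·H2O (cat.), pentane, reflux, Dean–Stark; crystallisation at −78 °C
Reagents that add atoms: none
Why: Acid-catalysed acetalisation with azeotropic removal of water should give mainly the cis dioxolanone, purified by crystallisation, in which the acetal carbon stores the lactic acid configuration (self-regeneration of stereocentres).

Step 4
Reactants: 6 (2S,5S)-2-tert-butyl-5-methyl-1,3-dioxolan-4-one; 7 allyl bromide (3-bromoprop-1-ene)
Product: 8 (2S,5R)-2-tert-butyl-5-methyl-5-(prop-2-en-1-yl)-1,3-dioxolan-4-one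
Conditions: LDA, THF, −78 °C; then 7, −78 to −30 °C
Reagents that add atoms: none
Why: Enolate alkylation: the planar lithium enolate is attacked on the face opposite the tert-butyl group, so allyl replaces H with retention and the quaternary centre C10 is set as R (bond C9–C10).

Step 5
Reactants: 8 (2S,5R)-2-tert-butyl-5-methyl-5-(prop-2-en-1-yl)-1,3-dioxolan-4-one
Product: 9 (2R)-2-hydroxy-N-methoxy-N,2-dimethylpent-4-enamide
Conditions: MeNH(OMe)·HCl, i-PrMgCl, THF, −20 to 0 °C; aq. NH4Cl
Reagents that add atoms: N,O-dimethylhydroxylamine hydrochloride, CNOC.Cl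
Why: Weinreb amide formation by aminolysis of the activated, acylal-type lactone carbonyl with the magnesium amide, which releases pivalaldehyde and frees the tertiary hydroxyl without touching C10.

Step 6
Reactants: 9 (2R)-2-hydroxy-N-methoxy-N,2-dimethylpent-4-enamide
Product: 10 (3R)-3-hydroxy-3-methylhex-5-en-2-one
Conditions: MeMgBr (3 equiv), THF, 0 °C; aq. NH4Cl
Reagents that add atoms: methylmagnesium bromide, C[Mg]Br
Why: Grignard addition to the Weinreb amide stops at the chelated tetrahedral adduct and gives the methyl ketone (C1, C2) on work-up, one equivalent being used up by the hydroxyl.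

Step 7
Reactants: 3 2-({[tert-butyl(dimethyl)silyl]oxy}methyl)prop-2-enoic acid; 10 (3R)-3-hydroxy-3-methylhex-5-en-2-one
Product: 12 (3R)-3-methyl-2-oxohex-5-en-3-yl 2-({[tert-butyl(dimethyl)silyl]oxy}methyl)prop-2-enoate, via acid chloride 11 (not isolated)
Conditions: 3, 1-chloro-N,N,2-trimethylprop-1-en-1-amine (Ghosez reagent), CH2Cl2, 0 °C to rt; then 10, DMAP, Et3N, CH2Cl2, rt to 40 °C
Reagents that add atoms: none
Why: DMAP-catalysed acylation of a tertiary α-ketol with an acid chloride, the usual entry to α-acyloxy ketones for 3(2H)-furanone synthesis; the neutral chloroenamine makes the acid chloride without acid that would cleave the silyl ether.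

Step 8
Reactants: 12 (3R)-3-methyl-2-oxohex-5-en-3-yl 2-({[tert-butyl(dimethyl)silyl]oxy}methyl)prop-2-enoate
Product: 14 (3R)-3-methyl-2,5-dioxopentan-3-yl 2-({[tert-butyl(dimethyl)silyl]oxy}methyl)prop-2-enoate, via ozonide 13 (not isolated)
Conditions: O3, CH2Cl2, −78 °C (Sudan Red 7B end-point); then PPh3, −78 °C to rt
Reagents that add atoms: ozone, [O-][O+]=O
Why: Ozonolysis with reductive work-up: ozone attacks the electron-rich monosubstituted alkene far faster than the 2-substituted acrylate, and the dye end-point stops the reaction there; the β-acyloxy aldehyde (C8) is used at once.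

Step 9
Reactants: 15 (2R)-2-ethenyloxirane; 16 (phenylselanyl)acetic acid
Product: 18 (5S)-5-ethenyl-3-(phenylselanyl)oxolan-2-one, via hydroxy acid 17 (not isolated)
Conditions: 16, LDA (2.1 equiv), THF, −78 to 0 °C; then 15, 0 °C to rt; 1 M HCl; then TsOH (cat.), benzene, rt
Reagents that add atoms: none
Why: Epoxide opening by a carboxylic acid dianion (SN2 at the unsubstituted carbon, as is usual under basic conditions) followed by acid-catalysed lactonisation; C6 is not a reacting centre, so the epoxide configuration is carried over.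

Step 10
Reactants: 18 (5S)-5-ethenyl-3-(phenylselanyl)oxolan-2-one
Product: 19 (5S)-5-ethenyl-3-(hydroxymethyl)-3-(phenylselanyl)oxolan-2-one
Conditions: LDA, THF, −78 °C; then CH2O (gas, from paraformaldehyde), −78 to −20 °C
Reagents that add atoms: formaldehyde, C=O
Why: Aldol addition of the α-seleno lactone enolate to monomeric formaldehyde introduces C13 at the correct oxidation level.

Step 11
Reactants: 19 (5S)-5-ethenyl-3-(hydroxymethyl)-3-(phenylselanyl)oxolan-2-one
Product: 21 (5R)-5-ethenyl-3-(hydroxymethyl)furan-2(5H)-one, via selenoxide 20 (not isolated)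
Conditions: 30% H2O2 (excess), pyridine, CH2Cl2, 0 °C to rt
Reagents that add atoms: none
Why: Selenide oxidation and selenoxide syn-elimination, which goes towards the ring CH2 and away from the carbinol carbon and so gives the endocyclic butenolide under nearly neutral conditions that spare the acidic C6–H.

Step 12
Reactants: 21 (5R)-5-ethenyl-3-(hydroxymethyl)furan-2(5H)-one
Product: 22 (5R)-3-(bromomethyl)-5-ethenylfuran-2(5H)-one
Conditions: CBr4, PPh3, CH2Cl2, 0 °C
Reagents that add atoms: tetrabromomethane, BrC(Br)(Br)Br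
Why: Appel bromination of the primary allylic alcohol is neutral and leaves the C6 stereocentre and the vinyl group alone.

Step 13
Reactants: 14 (3R)-3-methyl-2,5-dioxopentan-3-yl 2-({[tert-butyl(dimethyl)silyl]oxy}methyl)prop-2-enoate; 22 (5R)-3-(bromomethyl)-5-ethenylfuran-2(5H)-one
Product: 23 (8S)-alcohol, (3R,5S)-5-[(2R,3R)-2-ethenyl-4-methylidene-5-oxooxolan-3-yl]-5-hydroxy-3-methyl-2-oxopentan-3-yl 2-({[tert-butyl(dimethyl)silyl]oxy}methyl)prop-2-enoate
Conditions: CrCl2 (4 equiv), THF, 0 °C to rt; H2O
Reagents that add atoms: none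
Why: Nozaki–Hiyama allylation: the allylchromium species from 22 adds to the aldehyde, not the ketone, at its γ-carbon C7 through a chair Zimmerman–Traxler transition state on the face away from the C6 vinyl group, which should set C7 as R (trans lactone); because the ring-locked allyl geometry puts C6 and the aldehyde chain equatorial, the 7,8-anti alcohol (8S) is expected, and the next step inverts it.

Step 14
Reactants: 23 (8S)-alcohol; 24 isobutyric acid (2-methylpropanoic acid)
Product: 25 (3R,5R)-5-[(2R,3R)-2-ethenyl-4-methylidene-5-oxooxolan-3-yl]-3-methyl-5-[(2-methylpropanoyl)oxy]-2-oxopentan-3-yl 2-({[tert-butyl(dimethyl)silyl]oxy}methyl)prop-2-enoate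
Conditions: 24, PPh3, DIAD, toluene, 0 °C to rt
Reagents that add atoms: none
Why: Mitsunobu esterification: SN2 displacement of the C8 alkoxyphosphonium by isobutyrate inverts C8 to the required R configuration and installs the ester in the same operation.

Step 15
Reactants: 25 open-chain (8R)-isobutyrate diene
Product: 26 nine-membered (4Z)-enoate lactone (6R,7R,8R,10R): ring C3(=O)–C4(CH2OTBS)=C5–C6–C7–C8(O-isobutyryl)–C9–C10(CH3)(COCH3)–O, trans-fused at C6/C7 to the 13-methylene 12,6-olide
Conditions: Hoveyda–Grubbs II (15 mol%), toluene (1 mM), 90 °C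
Reagents that add atoms: none
Why: Ring-closing metathesis: the catalyst loads on the monosubstituted C5 vinyl group and closes onto the 1,1-disubstituted acrylate while the trans-fused γ-lactone holds the two chains gauche; the nine-membered ring admits only the cis (4Z) alkene, and the α-methylene lactone cannot compete because it would give a four-membered ring.

Step 16
Reactants: 26 nine-membered (4Z)-enoate lactone
Product: 29 15-O-TBS ether of the target, via hydroxy diketone 27 (not isolated), via hemiketal 28 (not isolated)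
Conditions: LiHMDS (1.2 equiv), THF (5 mM), −78 to −40 °C; AcOH; then PPTS (cat.), 4 Å MS, CH2Cl2, rt
Reagents that add atoms: none
Why: Proposed new method: LiHMDS deprotonates the C2 methyl group, the only enolisable position of the C1 ketone because C10 is quaternary, and the lithium enolate adds to the lactone carbonyl C3 through a five-membered transition state (C2–C1–C10–O–C3); this forms C2–C3 and with it the ten-membered carbocycle, and the adduct opens to the hydroxy 1,3-diketone 27, whose C10 hydroxyl returns to C3 under acid to give hemiketal 28 and, after loss of water across C2–C3, the 3(2H)-furanone. The closest known reaction is the Baker–Venkataraman O-to-C acyl shift of α-acyloxy ketones followed by acid cyclodehydration to 3(2H)-furanones, which has not been run across a medium-ring lactone. The carbocycle closes by 5-exo-trig attack of the enolate carbon on the ester carbonyl inside the nine-membered ring (a transannular Claisen condensation), and the furanone closes by 5-exo-trig hemiketalisation and dehydration. No stereocentre is formed, and C6, C7, C8 and C10 are not reacting centres. The step needs enolisation at C2 in preference to the isobutyrate α-CH, and 1,2- in preference to 1,4-addition to the enoate; the higher acidity of the methyl ketone towards a hindered, non-nucleophilic amide at −78 °C and the 1,5 relation of C2 and C3 (five- against seven-membered transition state for attack at C5) should secure both. High dilution should suppress intermolecular aldol and Michael reactions.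

Step 17
Reactants: 29 15-O-TBS ether of the target
Product: 30 target, CNP0176924.3
Conditions: HF·pyridine, pyridine/THF, 0 °C to rt
Reagents that add atoms: none
Why: Fluoride cleavage of the primary silyl ether with buffered, non-basic HF·pyridine should spare the α-methylene lactone, the furanone and the isobutyrate.

Compound list
1 | methyl 2-(hydroxymethyl)prop-2-enoate | C=C(CO)C(=O)OC | starting material
2 | methyl 2-({[tert-butyl(dimethyl)silyl]oxy}methyl)prop-2-enoate | C=C(CO[Si](C)(C)C(C)(C)C)C(=O)OC | intermediate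
3 | 2-({[tert-butyl(dimethyl)silyl]oxy}methyl)prop-2-enoic acid | C=C(CO[Si](C)(C)C(C)(C)C)C(=O)O | intermediate
4 | (S)-lactic acid | C[C@H](O)C(=O)O | starting material
5 | pivalaldehyde (2,2-dimethylpropanal) | CC(C)(C)C=O | starting material
6 | (2S,5S)-2-tert-butyl-5-methyl-1,3-dioxolan-4-one | C[C@@H]1O[C@H](C(C)(C)C)OC1=O | intermediate
7 | allyl bromide (3-bromoprop-1-ene) | C=CCBr | starting material
8 | (2S,5R)-2-tert-butyl-5-methyl-5-(prop-2-en-1-yl)-1,3-dioxolan-4-one | C[C@]1(CC=C)O[C@H](C(C)(C)C)OC1=O | intermediate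
9 | (2R)-2-hydroxy-N-methoxy-N,2-dimethylpent-4-enamide | C[C@@](O)(CC=C)C(=O)N(C)OC | intermediate
10 | (3R)-3-hydroxy-3-methylhex-5-en-2-one | C[C@@](O)(CC=C)C(C)=O | intermediate
11 | 2-({[tert-butyl(dimethyl)silyl]oxy}methyl)prop-2-enoyl chloride | C=C(CO[Si](C)(C)C(C)(C)C)C(=O)Cl | intermediate (not isolated)
12 | (3R)-3-methyl-2-oxohex-5-en-3-yl 2-({[tert-butyl(dimethyl)silyl]oxy}methyl)prop-2-enoate | C[C@@](OC(=O)C(=C)CO[Si](C)(C)C(C)(C)C)(CC=C)C(C)=O | intermediate
13 | ozonide of 12: (2R)-2-methyl-3-oxo-1-(1,2,4-trioxolan-3-yl)butan-2-yl 2-({[tert-butyl(dimethyl)silyl]oxy}methyl)prop-2-enoate | C[C@@](OC(=O)C(=C)CO[Si](C)(C)C(C)(C)C)(CC1OCOO1)C(C)=O | intermediate (not isolated)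
14 | (3R)-3-methyl-2,5-dioxopentan-3-yl 2-({[tert-butyl(dimethyl)silyl]oxy}methyl)prop-2-enoate | C[C@@](OC(=O)C(=C)CO[Si](C)(C)C(C)(C)C)(CC=O)C(C)=O | intermediate
15 | (2R)-2-ethenyloxirane | C=C[C@@H]1CO1 | starting material
16 | (phenylselanyl)acetic acid | OC(=O)C[Se]c1ccccc1 | starting material
17 | (4S)-4-hydroxy-2-(phenylselanyl)hex-5-enoic acid (C2 epimers) | C=C[C@@H](O)CC([Se]c1ccccc1)C(=O)O | intermediate (not isolated)
18 | (5S)-5-ethenyl-3-(phenylselanyl)oxolan-2-one (C3 epimers) | C=C[C@@H]1CC([Se]c2ccccc2)C(=O)O1 | intermediate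
19 | (5S)-5-ethenyl-3-(hydroxymethyl)-3-(phenylselanyl)oxolan-2-one (C3 epimers) | C=C[C@@H]1CC(CO)([Se]c2ccccc2)C(=O)O1 | intermediate
20 | selenoxide of 19: (5S)-5-ethenyl-3-(hydroxymethyl)-3-(phenylseleninyl)oxolan-2-one | C=C[C@@H]1CC(CO)([Se](=O)c2ccccc2)C(=O)O1 | intermediate (not isolated)
21 | (5R)-5-ethenyl-3-(hydroxymethyl)furan-2(5H)-one | C=C[C@@H]1C=C(CO)C(=O)O1 | intermediate
22 | (5R)-3-(bromomethyl)-5-ethenylfuran-2(5H)-one | C=C[C@@H]1C=C(CBr)C(=O)O1 | intermediate
23 | (8S)-alcohol: (3R,5S)-5-[(2R,3R)-2-ethenyl-4-methylidene-5-oxooxolan-3-yl]-5-hydroxy-3-methyl-2-oxopentan-3-yl 2-({[tert-butyl(dimethyl)silyl]oxy}methyl)prop-2-enoate | C=C[C@H]1OC(=O)C(=C)[C@@H]1[C@@H](O)C[C@@](C)(OC(=O)C(=C)CO[Si](C)(C)C(C)(C)C)C(C)=O | intermediate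
24 | isobutyric acid (2-methylpropanoic acid) | CC(C)C(=O)O | starting material
25 | (8R)-isobutyrate diene: (3R,5R)-5-[(2R,3R)-2-ethenyl-4-methylidene-5-oxooxolan-3-yl]-3-methyl-5-[(2-methylpropanoyl)oxy]-2-oxopentan-3-yl 2-({[tert-butyl(dimethyl)silyl]oxy}methyl)prop-2-enoate | C=C[C@H]1OC(=O)C(=C)[C@@H]1[C@H](OC(=O)C(C)C)C[C@@](C)(OC(=O)C(=C)CO[Si](C)(C)C(C)(C)C)C(C)=O | intermediate
26 | nine-membered (4Z)-enoate lactone (6R,7R,8R,10R) with 10-acetyl, 10-methyl, 8-O-isobutyryl, 4-CH2OTBS, trans-fused 13-methylene 12,6-olide | C=C1C(=O)O[C@@H]2/C=C(/CO[Si](C)(C)C(C)(C)C)C(=O)O[C@@](C)(C(C)=O)C[C@@H](OC(=O)C(C)C)[C@@H]12 | intermediate (key-step precursor)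
27 | ten-membered 10-hydroxy-1,3-diketone (4Z,6R,7R,8R,10R) with 8-O-isobutyryl, 15-OTBS, 13-methylene 12,6-olide | C=C1C(=O)O[C@@H]2/C=C(/CO[Si](C)(C)C(C)(C)C)C(=O)CC(=O)[C@](C)(O)C[C@@H](OC(=O)C(C)C)[C@@H]12 | intermediate (not isolated)
28 | bridged hemiketal of 27: 3-hydroxy-3,10-epoxy-1-ketone (C3 epimers) | C=C1C(=O)O[C@@H]2/C=C(/CO[Si](C)(C)C(C)(C)C)C3(O)CC(=O)[C@@](C)(C[C@@H](OC(=O)C(C)C)[C@@H]12)O3 | intermediate (not isolated)
29 | 15-O-TBS ether of the target (key-step product) | C=C1C(=O)O[C@@H]2/C=C(/CO[Si](C)(C)C(C)(C)C)C3=CC(=O)[C@@](C)(C[C@@H](OC(=O)C(C)C)[C@@H]12)O3 | intermediate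
30 | CNP0176924.3, (4Z,6R,7R,8R,10R)-furanone germacranolide 8-isobutyrate with free 15-OH | C=C1C(=O)O[C@@H]2/C=C(/CO)C3=CC(=O)[C@@](C)(C[C@@H](OC(=O)C(C)C)[C@@H]12)O3 | target

Total step count: 17. Longest linear sequence: 11 steps (steps 3–8, then 13–17).

Steps most likely to fail

Step 16 (proposed new method). The enolate may not reach C3 across the nine-membered ring in the required geometry, so that proton exchange, conjugate addition to the enoate or intermolecular aldol reaction take over. The fallback uses known chemistry and sets out from 12. The same LiHMDS acyl shift and acid cyclodehydration on this simple open-chain tertiary α-acyloxy methyl ketone, the classical furanone synthesis, should give (2R)-2-methyl-2-(prop-2-en-1-yl)-5-[3-(TBS-oxy)prop-1-en-2-yl]furan-3(2H)-one F1. Lemieux–Johnson cleavage of the allyl group (OsO4 cat., NaIO4, 2,6-lutidine) gives the furanone aldehyde F2. Chromium allylation with 22 as in step 13 gives the open-chain (8S)-alcohol F3. Ring-closing metathesis (Hoveyda–Grubbs II, toluene, high dilution) closes the ten-membered carbocycle at C4=C5 to the macrocyclic (8S)-alcohol F4. Mitsunobu esterification with 24 inverts C8 and comes back to the route at 29.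

Step 15. Cross-metathesis between the vinyl groups of two molecules (oligomers) may outrun closure of the strained cis-lactone onto the hindered, electron-poor acrylate. The fallback sets out from 25: the acyl shift is run first on the open-chain ester (LiHMDS, then PPTS) to give the open-chain furanone diene isobutyrate F5. The ring is then closed by metathesis at C4=C5 as a ten-membered carbocycle, which has no cis-ester constraint and whose 1,1-disubstituted alkene is no longer an acrylate. This comes back at 29 and bypasses 26.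

Step 14. At the hindered C8 the alkoxyphosphonium may eliminate towards C9, be captured by the neighbouring O10 ester carbonyl, or give ester with retention through activation of the acid; the hemiketal form of the γ-hydroxy ketone may also intercept the reagent. The fallback sets out from 22 and makes the (8R)-alcohol directly. Palladium-catalysed stannylation with hexabutylditin (Pd(PPh3)4, THF) gives the allylstannane (5R)-5-ethenyl-3-[(tributylstannyl)methyl]furan-2(5H)-one F6. Its BF3·OEt2-promoted addition to 14 at −78 °C goes through an open antiperiplanar transition state, which should give the 7,8-syn adduct, again anti to the C6 vinyl group, that is the (8R)-alcohol F7. Acylation with isobutyryl chloride and pyridine, with retention, comes back at 25.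

Further compounds
F1 | step 16 | (2R)-2-methyl-2-(prop-2-en-1-yl)-5-(3-{[tert-butyl(dimethyl)silyl]oxy}prop-1-en-2-yl)furan-3(2H)-one | C=CC[C@@]1(C)OC(C(=C)CO[Si](C)(C)C(C)(C)C)=CC1=O
F2 | step 16 | [(2R)-2-methyl-3-oxo-5-(3-{[tert-butyl(dimethyl)silyl]oxy}prop-1-en-2-yl)-2,3-dihydrofuran-2-yl]acetaldehyde | O=CC[C@@]1(C)OC(C(=C)CO[Si](C)(C)C(C)(C)C)=CC1=O
F3 | step 16 | open-chain furanone (8S)-alcohol: (4R,5R)-5-ethenyl-4-{(1S)-1-hydroxy-2-[(2R)-2-methyl-3-oxo-5-(3-{[tert-butyl(dimethyl)silyl]oxy}prop-1-en-2-yl)-2,3-dihydrofuran-2-yl]ethyl}-3-methylideneoxolan-2-one | C=C[C@H]1OC(=O)C(=C)[C@@H]1[C@@H](O)C[C@@]2(C)OC(C(=C)CO[Si](C)(C)C(C)(C)C)=CC2=O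
F4 | step 16 | macrocyclic (8S)-alcohol: 8-epi-8-O-deacyl derivative of 29 | C=C1C(=O)O[C@@H]2/C=C(/CO[Si](C)(C)C(C)(C)C)C3=CC(=O)[C@@](C)(C[C@H](O)[C@@H]12)O3
F5 | step 15 | open-chain furanone diene isobutyrate: (1R)-1-[(2R,3R)-2-ethenyl-4-methylidene-5-oxooxolan-3-yl]-2-[(2R)-2-methyl-3-oxo-5-(3-{[tert-butyl(dimethyl)silyl]oxy}prop-1-en-2-yl)-2,3-dihydrofuran-2-yl]ethyl 2-methylpropanoate | C=C[C@H]1OC(=O)C(=C)[C@@H]1[C@H](OC(=O)C(C)C)C[C@@]2(C)OC(C(=C)CO[Si](C)(C)C(C)(C)C)=CC2=O
F6 | step 14 | (5R)-5-ethenyl-3-[(tributylstannyl)methyl]furan-2(5H)-one | C=C[C@@H]1C=C(C[Sn](CCCC)(CCCC)CCCC)C(=O)O1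
F7 | step 14 | (8R)-alcohol: (3R,5R)-5-[(2R,3R)-2-ethenyl-4-methylidene-5-oxooxolan-3-yl]-5-hydroxy-3-methyl-2-oxopentan-3-yl 2-({[tert-butyl(dimethyl)silyl]oxy}methyl)prop-2-enoate | C=C[C@H]1OC(=O)C(=C)[C@@H]1[C@H](O)C[C@@](C)(OC(=O)C(=C)CO[Si](C)(C)C(C)(C)C)C(C)=O
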